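The methylcyclohexene ring is disconnected at the bond between C3'' (the allylic CH on flavone C8) and C4'' (the CH alpha to the aryl ketone) and redrawn as a vinylcyclobutane in which C4'' is bonded to the methyl-bearing carbon C1''. A borate that chelates the 2-hydroxyaryl ketone should open this strained bond to an enolate at C4'' and a C1''–C3'' allyl cation stabilised by the oxygenated flavone A ring; reclosure at C3'' expands the four-membered ring to the cyclohexene and funnels every cyclobutane epimer into the all-trans ring. The precursor is a 2-aroyl-3-aryl-1-methyl-1-styrylcyclobutane whose aryl-bearing carbon C5'' is set by rhodium-catalysed conjugate arylation.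

Key step: step 22

Remark: compounds 13–17 are racemic; in 18–20 and 32 only the aryl-bearing carbon C5'' is defined (R), the quaternary and α-keto carbons being epimer mixtures that step 22 erases; the ligand antipode in step 10 is the one that delivers this R centre.

Abbreviations: MOM = methoxymethyl, TBS = tert-butyldimethylsilyl, TIPS = triisopropylsilyl, prenyl = 3-methylbut-2-en-1-yl. Ring atoms of the cyclohexene: C1'' (methyl-bearing alkene carbon), C2'' (alkene CH), C3'' (CH on flavone C8), C4'' (CH bearing the aroyl group), C5'' (CH bearing the dihydroxyphenyl group), C6'' (CH2).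

**Aryl building blocks**

Step 1
Reactants: 1 resorcinol
Product: 2 1,3-bis(methoxymethoxy)benzene
Conditions: MOMCl, i-Pr2NEt, CH2Cl2, 0 → 25 °C
Reagents that add atoms: chloromethyl methyl ether, COCCl
Why: Double O-alkylation of the phenols (Williamson ether synthesis) gives the bis-MOM ether whose acetal oxygens later direct lithiation.

Step 2
Reactants: 2 1,3-bis(methoxymethoxy)benzene
Product: 4 1,3-bis(methoxymethoxy)-2-prenylbenzene, via 2-lithio arene 3 (not isolated)
Conditions: n-BuLi, THF, 0 → 25 °C; CuBr·SMe2 (10 mol%), prenyl bromide, −30 → 25 °C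
Reagents that add atoms: 1-bromo-3-methylbut-2-ene, CC(C)=CCBr
Why: Directed ortho-metalation occurs at C2 between the two OMOM groups, and copper-catalysed allylic substitution at the primary carbon of prenyl bromide should give the linear prenyl arene.

Step 3
Reactants: 4 1,3-bis(methoxymethoxy)-2-prenylbenzene
Product: 6 [2,4-bis(methoxymethoxy)-3-prenylphenyl]boronic acid, via aryllithium 5 (not isolated)
Conditions: n-BuLi, TMEDA, THF, 0 °C; B(Oi-Pr)3, −78 → 25 °C; H2O
Reagents that add atoms: triisopropyl borate, CC(C)OB(OC(C)C)OC(C)C; water, O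
Why: A second directed ortho-metalation next to an OMOM group (C2 is blocked), borate trapping and hydrolysis should give the boronic acid.

Step 4
Reactants: 2 1,3-bis(methoxymethoxy)benzene
Product: 7 1-bromo-2,4-bis(methoxymethoxy)benzene
Conditions: NBS, MeCN, 0 °C
Reagents that add atoms: N-bromosuccinimide, O=C1CCC(=O)N1Br
Why: Electrophilic aromatic bromination should go para to one OMOM and ortho to the other because the position between the two ethers is hindered.

Step 5
Reactants: 7 1-bromo-2,4-bis(methoxymethoxy)benzene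
Product: 9 [2,4-bis(methoxymethoxy)phenyl]boronic acid, via aryllithium 8 (not isolated)
Conditions: n-BuLi, THF, −78 °C; B(Oi-Pr)3, −78 → 25 °C; H2O
Reagents that add atoms: triisopropyl borate, CC(C)OB(OC(C)C)OC(C)C; water, O
Why: Bromine–lithium exchange at −78 °C and borylation give the boronic acid after hydrolysis.

**Cyclobutane fragment**

Step 6
Reactants: 10 cyclopropyl phenyl sulfide, 11 but-3-en-2-one
Product: 13 2-[1-(phenylsulfanyl)cyclopropyl]but-3-en-2-ol (racemic), via 1-lithiocyclopropyl phenyl sulfide 12 (not isolated)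
Conditions: n-BuLi, THF, 0 °C; then 11, −78 °C; H2O
Reagents that add atoms: none
Why: The sulfur-stabilised cyclopropyl anion adds 1,2 to the enone carbonyl at low temperature to give the tertiary allylic carbinol.

Step 7
Reactants: 13 2-[1-(phenylsulfanyl)cyclopropyl]but-3-en-2-ol
Product: 14 2-ethenyl-2-methylcyclobutan-1-one (racemic)
Conditions: TsOH·H2O (cat.), wet benzene, 80 °C
Reagents that add atoms: water, O
Why: Acid ionises the tertiary allylic alcohol, the cyclopropylcarbinyl cation expands to the sulfur-stabilised cyclobutyl cation, and its hydrolysis releases thiophenol and the cyclobutanone (semipinacol-type ring expansion).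

Step 8
Reactants: 14 2-ethenyl-2-methylcyclobutan-1-one
Product: 16 4-ethenyl-4-methylcyclobut-1-en-1-yl trifluoromethanesulfonate, via potassium enolate 15 (not isolated)
Conditions: KHMDS, THF, −78 °C; PhNTf2, −78 → 0 °C
Reagents that add atoms: N-phenylbis(trifluoromethanesulfonimide), O=S(=O)(N(c1ccccc1)S(=O)(=O)C(F)(F)F)C(F)(F)F
Why: The ketone can enolise only towards its CH2 side, so kinetic deprotonation and O-triflation should give a single cyclobutenyl triflate.

Step 9
Reactants: 16 4-ethenyl-4-methylcyclobut-1-en-1-yl trifluoromethanesulfonate, 6 [2,4-bis(methoxymethoxy)-3-prenylphenyl]boronic acid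
Product: 17 (4-ethenyl-4-methylcyclobut-1-en-1-yl)[2,4-bis(methoxymethoxy)-3-prenylphenyl]methanone
Conditions: PdCl2(dppf) (5 mol%), K2CO3, CO (1 atm), anisole, 60 °C
Reagents that add atoms: carbon monoxide, [C-]#[O+]
Why: Carbonylative Suzuki–Miyaura coupling (oxidative addition of the vinyl triflate, CO insertion, transmetalation) should give the aryl cyclobutenyl ketone, and the moderate temperature avoids electrocyclic opening of the cyclobutene.

Step 10
Reactants: 17 (4-ethenyl-4-methylcyclobut-1-en-1-yl)[2,4-bis(methoxymethoxy)-3-prenylphenyl]methanone, 9 [2,4-bis(methoxymethoxy)phenyl]boronic acid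
Product: 18 [(4R)-4-[2,4-bis(methoxymethoxy)phenyl]-2-ethenyl-2-methylcyclobutyl][2,4-bis(methoxymethoxy)-3-prenylphenyl]methanone (epimer mixture at C1 and C2 of the cyclobutane)
Conditions: [RhCl(C2H4)2]2 (2.5 mol%), Ph-bod* (5.5 mol%), KOH (0.3 eq), dioxane/H2O 10:1, 35 °C
Reagents that add atoms: none
Why: Hayashi–Miyaura rhodium-catalysed asymmetric 1,4-addition to the strained enone sets the aryl-bearing carbon C5'' by catalyst control (the remote Me/vinyl quaternary centre offers little facial bias), and the racemic quaternary carbon simply gives two epimers that are carried on together.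

Step 11
Reactants: 18 tetra-MOM cyclobutyl ketone
Product: 19 [(4R)-4-(2,4-dihydroxyphenyl)-2-ethenyl-2-methylcyclobutyl][2,4-dihydroxy-3-prenylphenyl]methanone
Conditions: 3 M HCl, MeOH, 40 °C
Reagents that add atoms: none
Why: Acid-catalysed methanolysis of the four MOM acetals frees the phenols at a stage where no acid-labile O-prenyl ether is present; the C-prenyl and vinyl groups should tolerate dilute acid at mild temperature.

Step 12
Reactants: 19 tetraphenol cyclobutyl ketone
Product: 20 [(4R)-4-[2,4-bis(TBS-oxy)phenyl]-2-ethenyl-2-methylcyclobutyl][4-(TBS-oxy)-2-hydroxy-3-prenylphenyl]methanone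
Conditions: TBSCl (3.3 eq), imidazole, DMF, 0 °C
Reagents that add atoms: tert-butyldimethylsilyl chloride, CC(C)(C)[Si](C)(C)Cl
Why: Silylation should protect the three free-standing phenols, whereas the phenol hydrogen-bonded to the ketone stays free for chelation in step 22.

**Flavone fragment**

Step 13
Reactants: 21 1-(2,4,6-trihydroxyphenyl)ethan-1-one
Product: 22 1-[2,6-dihydroxy-4-(TIPS-oxy)phenyl]ethan-1-one
Conditions: TIPSCl (1.0 eq), imidazole, DMF, 0 °C
Reagents that add atoms: triisopropylsilyl chloride, CC(C)[Si](Cl)(C(C)C)C(C)C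
Why: The para hydroxyl is the only one not hydrogen-bonded to the acetyl group and should be silylated selectively.

Step 14
Reactants: 22 1-[2,6-dihydroxy-4-(TIPS-oxy)phenyl]ethan-1-one
Product: 23 1-[2-hydroxy-6-(methoxymethoxy)-4-(TIPS-oxy)phenyl]ethan-1-one
Conditions: MOMCl (1.05 eq), i-Pr2NEt, CH2Cl2, 0 °C
Reagents that add atoms: chloromethyl methyl ether, COCCl
Why: The two ortho hydroxyls are equivalent, and after the first alkylation the remaining one is fully chelated to the carbonyl, so mono-protection is expected.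

Step 15
Reactants: 23 1-[2-hydroxy-6-(methoxymethoxy)-4-(TIPS-oxy)phenyl]ethan-1-one
Product: 24 1-[2-hydroxy-3-iodo-6-(methoxymethoxy)-4-(TIPS-oxy)phenyl]ethan-1-one
Conditions: NIS, CH2Cl2, 0 °C
Reagents that add atoms: N-iodosuccinimide, O=C1CCC(=O)N1I
Why: Electrophilic iodination of the electron-rich ring is expected ortho to the free phenol, which places iodine at the carbon that becomes C8 of the flavone.

Step 16
Reactants: 25 methyl 2,4-dihydroxybenzoate
Product: 26 methyl 2,4-bis(methoxymethoxy)benzoate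
Conditions: NaH, MOMCl, DMF, 0 → 25 °C
Reagents that add atoms: chloromethyl methyl ether, COCCl
Why: Williamson alkylation of both phenoxides, the chelated ortho one needing the strong base.

Step 17
Reactants: 24 1-[2-hydroxy-3-iodo-6-(methoxymethoxy)-4-(TIPS-oxy)phenyl]ethan-1-one, 26 methyl 2,4-bis(methoxymethoxy)benzoate
Product: 28 1-[2,4-bis(methoxymethoxy)phenyl]-3-[2-hydroxy-3-iodo-6-(methoxymethoxy)-4-(TIPS-oxy)phenyl]propane-1,3-dione, via dilithio phenoxide enolate 27 (not isolated)
Conditions: LiHMDS (3.5 eq), THF, −78 → 25 °C; H2O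
Reagents that add atoms: none
Why: Crossed Claisen condensation of the phenoxide–enolate dianion with the non-enolisable benzoate, driven by deprotonation of the 1,3-diketone.

Step 18
Reactants: 28 1,3-diketone
Product: 29 1-[2,4-bis(methoxymethoxy)phenyl]-3-[2-hydroxy-3-iodo-6-(methoxymethoxy)-4-(TIPS-oxy)phenyl]-2-prenylpropane-1,3-dione
Conditions: prenyl bromide, K2CO3, acetone, 25 °C
Reagents that add atoms: 1-bromo-3-methylbut-2-ene, CC(C)=CCBr
Why: C-Alkylation of the soft 1,3-diketone enolate at the central carbon installs the future 3-prenyl group; the chelated, iodine-flanked phenol should be much less nucleophilic.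

Step 19
Reactants: 29 2-prenyl-1,3-diketone
Product: 30 2-(2,4-dihydroxyphenyl)-5-hydroxy-8-iodo-3-prenyl-7-(TIPS-oxy)-4H-chromen-4-one
Conditions: conc. HCl, MeOH, 45 °C
Reagents that add atoms: none
Why: Cyclodehydration through the only free ortho hydroxyl (fast hemiketal formation and loss of water) fixes iodine at C8 before the slower MOM methanolysis frees the other phenols; the aryl TIPS ether should survive.

Step 20
Reactants: 30 8-iodoflavone triol
Product: 31 5-hydroxy-2-[2-hydroxy-4-(prenyloxy)phenyl]-8-iodo-3-prenyl-7-(TIPS-oxy)-4H-chromen-4-one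
Conditions: prenyl bromide (1.05 eq), K2CO3 (1.1 eq), acetone, 25 °C
Reagents that add atoms: 1-bromo-3-methylbut-2-ene, CC(C)=CCBr
Why: O-Alkylation should take the most acidic and least hindered 4'-hydroxyl; the 5-OH is chelated to the carbonyl and the 2'-OH is shielded by the 3-prenyl group.

**Union, ring expansion and deprotection**

Step 21
Reactants: 20 tris-TBS vinylcyclobutane, 31 8-iodoflavone
Product: 32 8-[(E)-2-{(3R)-3-[2,4-bis(TBS-oxy)phenyl]-2-[4-(TBS-oxy)-2-hydroxy-3-prenylbenzoyl]-1-methylcyclobutyl}ethenyl]-5-hydroxy-2-[2-hydroxy-4-(prenyloxy)phenyl]-3-prenyl-7-(TIPS-oxy)-4H-chromen-4-one (epimer mixture at C1 and C2 of the cyclobutane)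
Conditions: Pd2(dba)3 (2.5 mol%), [(t-Bu)3PH]BF4 (10 mol%), Cy2NMe, dioxane, 60 °C
Reagents that add atoms: none
Why: Mizoroki–Heck reaction: the aryl-palladium adds to the terminal carbon of the vinyl group, and syn β-hydride elimination can only give the (E)-styrene because the neighbouring carbon is quaternary.

Step 22
Reactants: 32 styrylcyclobutane
Product: 34 8-[(1S,5R,6S)-5-[2,4-bis(TBS-oxy)phenyl]-6-[4-(TBS-oxy)-2-hydroxy-3-prenylbenzoyl]-3-methylcyclohex-2-en-1-yl]-5-hydroxy-2-[2-hydroxy-4-(prenyloxy)phenyl]-3-prenyl-7-(TIPS-oxy)-4H-chromen-4-one, via ring-opened zwitterion 33 (not isolated)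
Conditions: B(OPh)3 (2.5 eq), 2,2'-biphenol (2.5 eq), PhCF3, 25 → 45 °C; then pH 7 buffer
Reagents that add atoms: none
Why: The borate chelates the 2-hydroxyaryl ketone, and the strained C4''–C1'' bond (flanked by the ketone α-carbon and a tertiary allylic carbon) should heterolyse to a boron enolate at C4'' and a C1''–C2''–C3'' allyl cation that is benzylic to the flavone A ring (O1 and O7 ortho, O5 para to C8); 33 is drawn as the free zwitterion. The closest known reaction types are the zwitterionic vinylcyclobutane-to-cyclohexene isomerisation of polar [2+2] adducts and the Lewis-acid opening of donor–acceptor cyclobutanes, the overall change being a formal [1,3] shift. The six-membered ring closes by attack of the enolate carbon on the cation terminus C3'', a 6-endo closure with the allyl unit inside the new ring; reclosure at C1'' (4-exo) or through the enolate oxygen (dihydropyran) is reversible, and the latter can also lead on by Claisen shift. C5'' is untouched and controls both new centres: in the chair-like closure its aryl group, the aroyl group on C4'' and the flavone on C3'' (delivered from the E-configured cation) should all become equatorial, and C4'' can additionally equilibrate by enolisation. The step needs ring closure to outrun fragmentation of the zwitterion into chalcone and diene and proton loss to an open-chain diene, which the tight ion pair in a non-basic, weakly polar medium is expected to secure, while the TIPS ether on O7 prevents capture of the cation as a chromene. All stereoisomers of 32 give the same zwitterion, so the epimer mixture should converge on one product.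

Step 23
Reactants: 34 silyl-protected cyclohexene
Product: 35 8-[(1S,5R,6S)-6-[2,4-dihydroxy-3-prenylbenzoyl]-5-(2,4-dihydroxyphenyl)-3-methylcyclohex-2-en-1-yl]-5,7-dihydroxy-2-[2-hydroxy-4-(prenyloxy)phenyl]-3-prenyl-4H-chromen-4-one (CNP0082413.1)
Conditions: TBAF, AcOH, THF, 0 °C
Reagents that add atoms: none
Why: Buffered fluoride cleaves the four aryl silyl ethers without acid, so the O-prenyl ether, the C-prenyl groups and the three stereocentres should be left untouched.

**Compound list**

1 | resorcinol | Oc1cccc(O)c1 | starting material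
2 | 1,3-bis(methoxymethoxy)benzene | COCOc1cccc(OCOC)c1 | intermediate
3 | [2,6-bis(methoxymethoxy)phenyl]lithium | COCOc1cccc(OCOC)c1[Li] | intermediate
4 | 1,3-bis(methoxymethoxy)-2-prenylbenzene | COCOc1cccc(OCOC)c1CC=C(C)C | intermediate
5 | [2,4-bis(methoxymethoxy)-3-prenylphenyl]lithium | COCOc1ccc([Li])c(OCOC)c1CC=C(C)C | intermediate
6 | [2,4-bis(methoxymethoxy)-3-prenylphenyl]boronic acid | COCOc1ccc(B(O)O)c(OCOC)c1CC=C(C)C | intermediate
7 | 1-bromo-2,4-bis(methoxymethoxy)benzene | COCOc1ccc(Br)c(OCOC)c1 | intermediate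
8 | [2,4-bis(methoxymethoxy)phenyl]lithium | COCOc1ccc([Li])c(OCOC)c1 | intermediate
9 | [2,4-bis(methoxymethoxy)phenyl]boronic acid | COCOc1ccc(B(O)O)c(OCOC)c1 | intermediate
10 | cyclopropyl phenyl sulfide | c1ccc(SC2CC2)cc1 | starting material
11 | but-3-en-2-one | CC(=O)C=C | starting material
12 | 1-lithiocyclopropyl phenyl sulfide | [Li]C1(Sc2ccccc2)CC1 | intermediate
13 | 2-[1-(phenylsulfanyl)cyclopropyl]but-3-en-2-ol (racemic) | CC(O)(C=C)C1(Sc2ccccc2)CC1 | intermediate
14 | 2-ethenyl-2-methylcyclobutan-1-one (racemic) | C=CC1(C)CCC1=O | intermediate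
15 | potassium 4-ethenyl-4-methylcyclobut-1-en-1-olate | C=CC1(C)CC=C1[O-].[K+] | intermediate
16 | 4-ethenyl-4-methylcyclobut-1-en-1-yl trifluoromethanesulfonate (racemic) | C=CC1(C)CC=C1OS(=O)(=O)C(F)(F)F | intermediate
17 | (4-ethenyl-4-methylcyclobut-1-en-1-yl)[2,4-bis(methoxymethoxy)-3-prenylphenyl]methanone (racemic) | C=CC1(C)CC=C1C(=O)c1ccc(OCOC)c(CC=C(C)C)c1OCOC | intermediate
18 | [(4R)-4-[2,4-bis(methoxymethoxy)phenyl]-2-ethenyl-2-methylcyclobutyl][2,4-bis(methoxymethoxy)-3-prenylphenyl]methanone, epimers at C1 and C2 | C=CC1(C)C[C@@H](c2ccc(OCOC)cc2OCOC)C1C(=O)c1ccc(OCOC)c(CC=C(C)C)c1OCOC | intermediate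
19 | [(4R)-4-(2,4-dihydroxyphenyl)-2-ethenyl-2-methylcyclobutyl][2,4-dihydroxy-3-prenylphenyl]methanone, epimers at C1 and C2 | C=CC1(C)C[C@@H](c2ccc(O)cc2O)C1C(=O)c1ccc(O)c(CC=C(C)C)c1O | intermediate
20 | [(4R)-4-[2,4-bis(TBS-oxy)phenyl]-2-ethenyl-2-methylcyclobutyl][4-(TBS-oxy)-2-hydroxy-3-prenylphenyl]methanone, epimers at C1 and C2 | C=CC1(C)C[C@@H](c2ccc(O[Si](C)(C)C(C)(C)C)cc2O[Si](C)(C)C(C)(C)C)C1C(=O)c1ccc(O[Si](C)(C)C(C)(C)C)c(CC=C(C)C)c1O | intermediate
21 | 1-(2,4,6-trihydroxyphenyl)ethan-1-one | CC(=O)c1c(O)cc(O)cc1O | starting material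
22 | 1-[2,6-dihydroxy-4-(TIPS-oxy)phenyl]ethan-1-one | CC(=O)c1c(O)cc(O[Si](C(C)C)(C(C)C)C(C)C)cc1O | intermediate
23 | 1-[2-hydroxy-6-(methoxymethoxy)-4-(TIPS-oxy)phenyl]ethan-1-one | CC(=O)c1c(O)cc(O[Si](C(C)C)(C(C)C)C(C)C)cc1OCOC | intermediate
24 | 1-[2-hydroxy-3-iodo-6-(methoxymethoxy)-4-(TIPS-oxy)phenyl]ethan-1-one | CC(=O)c1c(O)c(I)c(O[Si](C(C)C)(C(C)C)C(C)C)cc1OCOC | intermediate
25 | methyl 2,4-dihydroxybenzoate | COC(=O)c1ccc(O)cc1O | starting material
26 | methyl 2,4-bis(methoxymethoxy)benzoate | COC(=O)c1ccc(OCOC)cc1OCOC | intermediate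
27 | dilithium phenoxide–enolate of 24 | C=C(O[Li])c1c(O[Li])c(I)c(O[Si](C(C)C)(C(C)C)C(C)C)cc1OCOC | intermediate
28 | 1-[2,4-bis(methoxymethoxy)phenyl]-3-[2-hydroxy-3-iodo-6-(methoxymethoxy)-4-(TIPS-oxy)phenyl]propane-1,3-dione | O=C(CC(=O)c1ccc(OCOC)cc1OCOC)c1c(O)c(I)c(O[Si](C(C)C)(C(C)C)C(C)C)cc1OCOC | intermediate
29 | 1-[2,4-bis(methoxymethoxy)phenyl]-3-[2-hydroxy-3-iodo-6-(methoxymethoxy)-4-(TIPS-oxy)phenyl]-2-prenylpropane-1,3-dione | O=C(C(CC=C(C)C)C(=O)c1ccc(OCOC)cc1OCOC)c1c(O)c(I)c(O[Si](C(C)C)(C(C)C)C(C)C)cc1OCOC | intermediate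
30 | 2-(2,4-dihydroxyphenyl)-5-hydroxy-8-iodo-3-prenyl-7-(TIPS-oxy)-4H-chromen-4-one | CC(C)=CCc1c(-c2ccc(O)cc2O)oc2c(I)c(O[Si](C(C)C)(C(C)C)C(C)C)cc(O)c2c1=O | intermediate
31 | 5-hydroxy-2-[2-hydroxy-4-(prenyloxy)phenyl]-8-iodo-3-prenyl-7-(TIPS-oxy)-4H-chromen-4-one | CC(C)=CCOc1ccc(-c2oc3c(I)c(O[Si](C(C)C)(C(C)C)C(C)C)cc(O)c3c(=O)c2CC=C(C)C)c(O)c1 | intermediate
32 | 8-[(E)-2-{(3R)-3-[2,4-bis(TBS-oxy)phenyl]-2-[4-(TBS-oxy)-2-hydroxy-3-prenylbenzoyl]-1-methylcyclobutyl}ethenyl]-5-hydroxy-2-[2-hydroxy-4-(prenyloxy)phenyl]-3-prenyl-7-(TIPS-oxy)-4H-chromen-4-one, epimers at C1 and C2 of the cyclobutane | CC(C)=CCOc1ccc(-c2oc3c(/C=C/C4(C)C[C@@H](c5ccc(O[Si](C)(C)C(C)(C)C)cc5O[Si](C)(C)C(C)(C)C)C4C(=O)c4ccc(O[Si](C)(C)C(C)(C)C)c(CC=C(C)C)c4O)c(O[Si](C(C)C)(C(C)C)C(C)C)cc(O)c3c(=O)c2CC=C(C)C)c(O)c1 | intermediate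
33 | ring-opened zwitterion (enolate at C4'', allyl cation C1''–C3''; boron-bound in the flask, drawn free) | CC(C)=CCOc1ccc(-c2oc3c(/C=C/[C+](C)C[C@@H](c5ccc(O[Si](C)(C)C(C)(C)C)cc5O[Si](C)(C)C(C)(C)C)C=C([O-])c4ccc(O[Si](C)(C)C(C)(C)C)c(CC=C(C)C)c4O)c(O[Si](C(C)C)(C(C)C)C(C)C)cc(O)c3c(=O)c2CC=C(C)C)c(O)c1 | intermediate
34 | 8-[(1S,5R,6S)-5-[2,4-bis(TBS-oxy)phenyl]-6-[4-(TBS-oxy)-2-hydroxy-3-prenylbenzoyl]-3-methylcyclohex-2-en-1-yl]-5-hydroxy-2-[2-hydroxy-4-(prenyloxy)phenyl]-3-prenyl-7-(TIPS-oxy)-4H-chromen-4-one | CC(C)=CCOc1ccc(-c2oc3c([C@H]4C=C(C)C[C@@H](c5ccc(O[Si](C)(C)C(C)(C)C)cc5O[Si](C)(C)C(C)(C)C)[C@@H]4C(=O)c4ccc(O[Si](C)(C)C(C)(C)C)c(CC=C(C)C)c4O)c(O[Si](C(C)C)(C(C)C)C(C)C)cc(O)c3c(=O)c2CC=C(C)C)c(O)c1 | intermediate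
35 | 8-[(1S,5R,6S)-6-[2,4-dihydroxy-3-prenylbenzoyl]-5-(2,4-dihydroxyphenyl)-3-methylcyclohex-2-en-1-yl]-5,7-dihydroxy-2-[2-hydroxy-4-(prenyloxy)phenyl]-3-prenyl-4H-chromen-4-one | CC(C)=CCOc1ccc(-c2oc3c([C@H]4C=C(C)C[C@@H](c5ccc(O)cc5O)[C@@H]4C(=O)c4ccc(O)c(CC=C(C)C)c4O)c(O)cc(O)c3c(=O)c2CC=C(C)C)c(O)c1 | target

**Step count and risks**

Total step count: 23. Longest linear sequence: 10 steps (for example steps 1, 2, 3, 9, 10, 11, 12, 21, 22, 23).

Steps most likely to fail:

1. Step 22 (ring expansion). The zwitterion may fragment into chalcone and diene and recombine without stereocontrol, eroding enantiopurity. It may also lose a proton to give open-chain dienes, or close with the flavone cis to the aroyl group if equilibration is slow. Fallback: the push is moved from the Lewis acid to a free phenoxide and the order of the last two steps is reversed. Compound 32 is desilylated with TBAF/AcOH to 8-[(E)-2-{(3R)-2-[2,4-dihydroxy-3-prenylbenzoyl]-3-(2,4-dihydroxyphenyl)-1-methylcyclobutyl}ethenyl]-5,7-dihydroxy-2-[2-hydroxy-4-(prenyloxy)phenyl]-3-prenyl-4H-chromen-4-one F1. Mild base (DBU or aqueous NaHCO3/MeCN, 25 °C) should then let the 7-phenoxide expel the enolate through the styryl unit (retro-Michael to a vinylogous ortho-quinone methide), and intramolecular Michael addition of the enolate at C3'' closes the cyclohexene under thermodynamic control. This sets out from 32 and comes back to the route at the target 35.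

2. Step 10 (conjugate arylation). Insertion into the trisubstituted acylcyclobutene may be slow, the ortho-alkoxy boronic acid may protodeboronate, or facial selectivity may be low for one enantiomer of the racemic enone. Fallback: the better-precedented cyclobutenoate is used. Triflate 16 is methoxycarbonylated (Pd(PPh3)4, CO, MeOH, Et3N, DMF, 50 °C) to methyl 4-ethenyl-4-methylcyclobut-1-ene-1-carboxylate F2. Rhodium/chiral-diene 1,4-addition of 9 gives methyl (4R)-4-[2,4-bis(methoxymethoxy)phenyl]-2-ethenyl-2-methylcyclobutane-1-carboxylate F3. MeNHOMe·HCl/i-PrMgCl converts it into (4R)-4-[2,4-bis(methoxymethoxy)phenyl]-2-ethenyl-N-methoxy-N,2-dimethylcyclobutane-1-carboxamide F4, and addition of aryllithium 5 (made from 4 as in step 3) at −78 °C gives the ketone. This sets out from 16 and comes back at 18, bypassing step 9 as well.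

3. Step 21 (Heck coupling). Oxidative addition and insertion at the doubly ortho-substituted iodide may be slow, the alkylpalladium may open the cyclobutane by β-carbon elimination, or the product may rearrange prematurely under heat. Fallback: the polarity of the coupling is inverted. Iodide 31 is borylated (B2pin2, PdCl2(dppf), KOAc, dioxane, 80 °C) to 5-hydroxy-2-[2-hydroxy-4-(prenyloxy)phenyl]-3-prenyl-8-(4,4,5,5-tetramethyl-1,3,2-dioxaborolan-2-yl)-7-(TIPS-oxy)-4H-chromen-4-one F5. An oxidative boron-Heck reaction with 20 (Pd(OAc)2, 2,9-dimethyl-1,10-phenanthroline, O2, DMA, 40 °C) then starts from transmetalation and runs without base near room temperature. This sets out from 31 and comes back at 32.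

Further compounds
F1 | step 22 | 8-[(E)-2-{(3R)-2-[2,4-dihydroxy-3-prenylbenzoyl]-3-(2,4-dihydroxyphenyl)-1-methylcyclobutyl}ethenyl]-5,7-dihydroxy-2-[2-hydroxy-4-(prenyloxy)phenyl]-3-prenyl-4H-chromen-4-one | CC(C)=CCOc1ccc(-c2oc3c(/C=C/C4(C)C[C@@H](c5ccc(O)cc5O)C4C(=O)c4ccc(O)c(CC=C(C)C)c4O)c(O)cc(O)c3c(=O)c2CC=C(C)C)c(O)c1
F2 | step 10 | methyl 4-ethenyl-4-methylcyclobut-1-ene-1-carboxylate | C=CC1(C)CC=C1C(=O)OC
F3 | step 10 | methyl (4R)-4-[2,4-bis(methoxymethoxy)phenyl]-2-ethenyl-2-methylcyclobutane-1-carboxylate | C=CC1(C)C[C@@H](c2ccc(OCOC)cc2OCOC)C1C(=O)OC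
F4 | step 10 | (4R)-4-[2,4-bis(methoxymethoxy)phenyl]-2-ethenyl-N-methoxy-N,2-dimethylcyclobutane-1-carboxamide | C=CC1(C)C[C@@H](c2ccc(OCOC)cc2OCOC)C1C(=O)N(C)OC
F5 | step 21 | 5-hydroxy-2-[2-hydroxy-4-(prenyloxy)phenyl]-3-prenyl-8-(4,4,5,5-tetramethyl-1,3,2-dioxaborolan-2-yl)-7-(TIPS-oxy)-4H-chromen-4-one | CC(C)=CCOc1ccc(-c2oc3c(B4OC(C)(C)C(C)(C)O4)c(O[Si](C(C)C)(C(C)C)C(C)C)cc(O)c3c(=O)c2CC=C(C)C)c(O)c1
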